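Micromolar for micromolar was how I supposed the impurity took free catalyst, as a stoichiometric poison, though no earlier run tests that.

| flask | starting material | second substrate | free catalyst | impurity | remark |
|---|---|---|---|---|---|
| north-west | 10 mM | 20 mM | 30 µM | 5.7 µM | run made earlier |
| flask | 10 mM | 20.0 mM | 15 µM | 5.7 µM |  |

north-west run (percent of the starting material charged)

| time / s | target / % | starting material / % |
|---|---|---|
| 10.0 | 6 | 89 |
| 12.0 | 10 | 92 |
| 20.0 | 16 | 84 |
| 25.0 | 17 | 81 |
| 40.0 | 27 | 72 |
| 50.0 | 36 | 64 |

(each reading ± 1.5 percentage points)

- no earlier run changes the charge of free catalyst; that part of a forecast is a guess

- factor on the rate of making target when 10% of the starting material are converted if free catalyst is charged twice over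
- factor on the rate when 10% of the starting material are converted if free catalyst is charged at 150 µM instead

The north-west run shows target climbing steadily at a charge of 30 µM, which is the flask's charge doubled. It cannot test the effect of the charge, however, since it stands alone at that charge. I compared charges at one fixed conversion, where the substrates stand at the same fractions of their charges, and took the rate as proportional to the catalyst left working.

I then turned the question round. On that supposition, for a charge raised n-fold to raise the rate by plain n, the impurity's share of the charge must be nil, but in the flask I reckoned it at 38.0%. So I computed the correction alone, and kept one quantity, 0.613: the surcharge, the impurity charged over the catalyst charge left working. I let the added catalyst count in full and measured it against the reduced working part, which gives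

factor = n + (n − 1) × surcharge

doubled: 2 + 0.613 = 2.61

at 150 µM, where n is 10.0: 15.5

The forecast gave 2.4 (range 1.6 to 2.8) and 13.5 (range 6 to 17), both lower than my figures, with the words “Dimerisation or other limits at high loading would lower them, so I shade down and keep wide ranges”.

The flask gave 2.61 and 15.5.

    starting material + free catalyst ⇌ catalyst intermediate A (K = 78.0 M⁻¹, k = 1200 M⁻¹ s⁻¹)
    catalyst intermediate A → free catalyst + target (k = 21.0 s⁻¹)
    second substrate + free catalyst ⇌ catalyst intermediate B (K = 88.0 M⁻¹, k = 1300 M⁻¹ s⁻¹)
    catalyst intermediate B → free catalyst + second product (k = 18.0 s⁻¹)
    free catalyst + impurity → spent catalyst (k = 90000 M⁻¹ s⁻¹)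

Part of the reason for the size of the flask's rate shows in the flask run without the loss of free catalyst to spent catalyst through the impurity. There the rate at 10% conversion came to 1.61 times the actual one, and 1 plus the surcharge is 1.61. In the actual flask, spent catalyst held 37.9% of the catalyst charged by 0.250 min. A plain factor of 2 on doubling needs apparent order 1.0 in free catalyst, the value in that run without the poisoning, against 1.6 in the actual flask.

All runs were generated by integration with made-up constants; the scatter is artificial.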